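The route rests on cutting ring C where it meets ring A: C4–C4a and O1–C8a. C4a and C8a thereby become the two carbons of an aryne. The feature exploited is the C5 oxygen next to C4a, which polarises that triple bond. The C2 alkoxide of an acyclic, stereodefined chloro alcohol adds at C8a. The aryl anion left at C4a displaces chloride from C4, so ring C closes in one operation without touching C2 or C3, and the syn diol pattern becomes the 2,3-cis flavan. The precursors are a fluoroarene (O5 as MOM, O7 as benzyl) and a chlorohydrin ether (O3 as MOM). O3 and O5 are later freed and galloylated together.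

Key step: step 6

Assumption: compounds 1, 4, 5 and 18 are taken as purchasable, and flavan numbering (O1, C2, C3, C4, C4a, C5 to C8, C8a) is used for the corresponding atoms of all intermediates.

Step 1
Reactants: 1 3,5-difluorophenol
Product: 2 1,3-difluoro-5-(methoxymethoxy)benzene
Conditions: NaH, MOMCl, THF, 0 °C → rt
Reagents that add atoms: chloromethyl methyl ether (MOMCl), COCCl
Why: Williamson-type O-alkylation of the sodium phenoxide installs the acetal that later serves both as the removable mask of O5 and as the directing group for lithiation.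

Step 2
Reactants: 2 1,3-difluoro-5-(methoxymethoxy)benzene
Product: 3 1-(benzyloxy)-3-fluoro-5-(methoxymethoxy)benzene
Conditions: BnOH (1.0 equiv), NaH, NMP, 100 °C
Reagents that add atoms: benzyl alcohol, OCc1ccccc1
Why: Nucleophilic aromatic substitution (SNAr) of one of two equivalent fluorides by sodium benzyloxide, a reaction type established for 3,5-difluoroalkoxybenzenes, should stop after one exchange because the remaining fluoride has lost the inductive help of its partner, and the MOM acetal is inert to base.

Step 3
Reactants: 4 3,4,5-tris(benzyloxy)benzaldehyde, 5 3-(methoxymethoxy)prop-1-ene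
Product: 8 (1R,2R)-2-(methoxymethoxy)-1-[3,4,5-tris(benzyloxy)phenyl]but-3-en-1-ol, via allyllithium 6 (not isolated), via allylborane 7 (not isolated)
Conditions: 5, s-BuLi, THF, −78 °C; (−)-Ipc2BOMe; BF3·OEt2; 4, −78 °C → rt; NaOH, H2O2
Reagents that add atoms: none
Why: Brown alkoxyallylboration, in which the (Z)-γ-alkoxyallylborane 7 adds through a closed chair transition state, so that the Z geometry gives the syn relationship and the isopinocampheyl groups derived from (+)-α-pinene direct attack to the Si face of 4, which sets C2 (R) and C3 (R) of the target.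

Step 4
Reactants: 8 (1R,2R)-2-(methoxymethoxy)-1-[3,4,5-tris(benzyloxy)phenyl]but-3-en-1-ol
Product: 10 (1R,2R)-2-(methoxymethoxy)-1-[3,4,5-tris(benzyloxy)phenyl]propane-1,3-diol, via aldehyde 9 (not isolated)
Conditions: OsO4 (cat.), NaIO4, 2,6-lutidine, dioxane–H2O, rt; then NaBH4, MeOH, 0 °C
Reagents that add atoms: osmium tetroxide, O=[Os](=O)(=O)=O (its oxygen is replenished by sodium periodate, [Na+].[O-]I(=O)(=O)=O)
Why: Lemieux–Johnson cleavage of the terminal alkene and immediate borohydride reduction of the crude aldehyde 9 trim the vinyl group to C4 as CH2OH, the lutidine buffer guarding the β-hydroxy aldehyde against retro-aldol cleavage and epimerisation and the mild oxidant sparing the electron-rich arenes.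

Step 5
Reactants: 10 (1R,2R)-2-(methoxymethoxy)-1-[3,4,5-tris(benzyloxy)phenyl]propane-1,3-diol
Product: 11 (1R,2S)-3-chloro-2-(methoxymethoxy)-1-[3,4,5-tris(benzyloxy)phenyl]propan-1-ol
Conditions: PPh3, CCl4, pyridine, 0 °C → rt
Reagents that add atoms: carbon tetrachloride, ClC(Cl)(Cl)Cl
Why: Appel chlorination in pyridine, a method known to single out primary hydroxyl groups of polyols, replaces only the CH2OH oxygen by SN2, so neither stereocentre is touched (the descriptor of the MOM-bearing carbon changes from R to S only because chlorine raises the rank of C4).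

Step 6
Reactants: 3 1-(benzyloxy)-3-fluoro-5-(methoxymethoxy)benzene, 11 (1R,2S)-3-chloro-2-(methoxymethoxy)-1-[3,4,5-tris(benzyloxy)phenyl]propan-1-ol
Product: 16 (2R,3R)-7-(benzyloxy)-3,5-bis(methoxymethoxy)-2-[3,4,5-tris(benzyloxy)phenyl]chromane, via aryllithium 12 (not isolated), via potassium alkoxide 13 (not isolated), via aryne 14 (not isolated), via arylpotassium 15 (not isolated)
Conditions: 3 (1.5 equiv), n-BuLi, THF, −78 °C; 11, KH, THF, −20 °C; cold 12 added slowly to 13, −20 °C → rt
Reagents that add atoms: none
Why: Proposed new method: n-BuLi removes the ring proton of 3 that lies between F and OMOM (acidified by fluorine and the only fluorine-flanked site chelated by the MOM group), and when the cold aryllithium 12 meets the warmer solution of alkoxide 13 it loses LiF to give aryne 14, whose carbon remote from OMOM (future C8a) takes up the alkoxide oxygen because the σ-withdrawing C5 oxygen distorts the triple bond and stabilises charge on the adjacent carbon (future C4a), after which arylpotassium 15 displaces the primary chloride at C4. The closest known reaction types are the meta-selective C–O coupling of potassium alkoxides with 3-alkoxyarynes, the multicomponent benzyne couplings in which the aryl-metal formed by nucleophile addition is caught by an electrophile, and the Parham cyclialkylation, and what is new is their combination with an alkoxide as first partner and an internal alkyl chloride as second. Ring C closes in the 6-exo-tet mode. No stereocentre is formed, and since the C2–O and C3–O bonds are never broken the syn (1R,2S) array of 11 is carried unchanged into the (2R,3R)-cis flavan. Three selectivities are needed: the alkoxide must beat the aryllithium to the aryne (slow inverse addition keeps 12 scarce and 13 abundant), the aryl anion must close before it is protonated (butane and hydrogen are the only by-products of the two metalations, so the medium holds no acid), and the alkoxide must leave its own chloride alone (4-exo-tet oxetane closure and Grob-type fragmentation of a γ-chloro alkoxide are slow at −20 °C, whereas the far more nucleophilic aryl anion closes a six-membered ring). O5 and O7 are told apart in the same event, since the MOM-bearing oxygen necessarily ends up beside C4a.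

Step 7
Reactants: 16 (2R,3R)-7-(benzyloxy)-3,5-bis(methoxymethoxy)-2-[3,4,5-tris(benzyloxy)phenyl]chromane
Product: 17 (2R,3R)-7-(benzyloxy)-2-[3,4,5-tris(benzyloxy)phenyl]chromane-3,5-diol
Conditions: ZnBr2, n-PrSH, CH2Cl2, 0 °C → rt
Reagents that add atoms: none
Why: Lewis acid and thiol mediated acetal cleavage removes the aryl MOM at O5 and the alkyl MOM at O3 together while the benzyl ethers stay, and the thiol binds the formaldehyde unit as a dithioacetal so that it cannot alkylate the electron-rich ring A, with C2 and C3 untouched.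

Step 8
Reactants: 17 (2R,3R)-7-(benzyloxy)-2-[3,4,5-tris(benzyloxy)phenyl]chromane-3,5-diol, 18 3,4,5-tris(benzyloxy)benzoic acid
Product: 19 (2R,3R)-7-(benzyloxy)-2-[3,4,5-tris(benzyloxy)phenyl]chromane-3,5-diyl bis[3,4,5-tris(benzyloxy)benzoate]
Conditions: 18 (2.5 equiv), DCC, DMAP (cat.), CH2Cl2, rt
Reagents that add atoms: none
Why: Steglich esterification acylates the C5 phenol and the C3 alcohol, the only two free hydroxyl groups, in the same operation without touching C2 or C3.

Step 9
Reactants: 19 (2R,3R)-7-(benzyloxy)-2-[3,4,5-tris(benzyloxy)phenyl]chromane-3,5-diyl bis[3,4,5-tris(benzyloxy)benzoate]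
Product: 20 epigallocatechin 3,5-digallate
Conditions: H2 (1 atm), Pd(OH)2/C, THF, rt
Reagents that add atoms: none
Why: Catalytic hydrogenolysis removes all ten benzyl ethers under neutral conditions that leave both gallate esters and the two stereocentres intact, the non-nucleophilic solvent sparing the labile C5 aryl ester.

Compound list
1 | 3,5-difluorophenol | Oc1cc(F)cc(F)c1 | starting material
2 | 1,3-difluoro-5-(methoxymethoxy)benzene | COCOc1cc(F)cc(F)c1 | intermediate
3 | 1-(benzyloxy)-3-fluoro-5-(methoxymethoxy)benzene | COCOc1cc(F)cc(OCc2ccccc2)c1 | intermediate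
4 | 3,4,5-tris(benzyloxy)benzaldehyde | O=Cc1cc(OCc2ccccc2)c(OCc2ccccc2)c(OCc2ccccc2)c1 | starting material
5 | 3-(methoxymethoxy)prop-1-ene | C=CCOCOC | starting material
6 | (Z)-3-(methoxymethoxy)allyllithium | COCO/C=C\C[Li] | intermediate
7 | [(Z)-3-(methoxymethoxy)allyl]diisopinocampheylborane, Ipc groups from (+)-α-pinene | COCO/C=C\CB([C@@H]1C[C@@H]2C[C@H]([C@H]1C)C2(C)C)[C@@H]1C[C@@H]2C[C@H]([C@H]1C)C2(C)C | intermediate
8 | (1R,2R)-2-(methoxymethoxy)-1-[3,4,5-tris(benzyloxy)phenyl]but-3-en-1-ol | C=C[C@@H](OCOC)[C@@H](c1cc(OCc2ccccc2)c(OCc2ccccc2)c(OCc2ccccc2)c1)O | intermediate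
9 | (2S,3R)-3-hydroxy-2-(methoxymethoxy)-3-[3,4,5-tris(benzyloxy)phenyl]propanal | O=C[C@@H](OCOC)[C@@H](c1cc(OCc2ccccc2)c(OCc2ccccc2)c(OCc2ccccc2)c1)O | intermediate
10 | (1R,2R)-2-(methoxymethoxy)-1-[3,4,5-tris(benzyloxy)phenyl]propane-1,3-diol | OC[C@@H](OCOC)[C@@H](c1cc(OCc2ccccc2)c(OCc2ccccc2)c(OCc2ccccc2)c1)O | intermediate
11 | (1R,2S)-3-chloro-2-(methoxymethoxy)-1-[3,4,5-tris(benzyloxy)phenyl]propan-1-ol | ClC[C@@H](OCOC)[C@@H](c1cc(OCc2ccccc2)c(OCc2ccccc2)c(OCc2ccccc2)c1)O | intermediate
12 | [4-(benzyloxy)-2-fluoro-6-(methoxymethoxy)phenyl]lithium | COCOc1cc(OCc2ccccc2)cc(F)c1[Li] | intermediate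
13 | potassium alkoxide of 11 | ClC[C@@H](OCOC)[C@@H](c1cc(OCc2ccccc2)c(OCc2ccccc2)c(OCc2ccccc2)c1)[O-].[K+] | intermediate
14 | 5-(benzyloxy)-3-(methoxymethoxy)benzyne | COCOC1=CC(OCc2ccccc2)=CC#C1 | intermediate
15 | {4-(benzyloxy)-2-(methoxymethoxy)-6-[(1R,2S)-3-chloro-2-(methoxymethoxy)-1-[3,4,5-tris(benzyloxy)phenyl]propoxy]phenyl}potassium | ClC[C@@H](OCOC)[C@@H](c1cc(OCc2ccccc2)c(OCc2ccccc2)c(OCc2ccccc2)c1)Oc1cc(OCc2ccccc2)cc(OCOC)c1[K] | intermediate
16 | (2R,3R)-7-(benzyloxy)-3,5-bis(methoxymethoxy)-2-[3,4,5-tris(benzyloxy)phenyl]chromane | COCOc1cc(OCc2ccccc2)cc2c1C[C@@H](OCOC)[C@@H](c1cc(OCc3ccccc3)c(OCc3ccccc3)c(OCc3ccccc3)c1)O2 | intermediate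
17 | (2R,3R)-7-(benzyloxy)-2-[3,4,5-tris(benzyloxy)phenyl]chromane-3,5-diol | Oc1cc(OCc2ccccc2)cc2c1C[C@@H](O)[C@@H](c1cc(OCc3ccccc3)c(OCc3ccccc3)c(OCc3ccccc3)c1)O2 | intermediate
18 | 3,4,5-tris(benzyloxy)benzoic acid | OC(=O)c1cc(OCc2ccccc2)c(OCc2ccccc2)c(OCc2ccccc2)c1 | starting material
19 | (2R,3R)-7-(benzyloxy)-2-[3,4,5-tris(benzyloxy)phenyl]chromane-3,5-diyl bis[3,4,5-tris(benzyloxy)benzoate] | O=C(Oc1cc(OCc2ccccc2)cc2c1C[C@@H](OC(=O)c1cc(OCc3ccccc3)c(OCc3ccccc3)c(OCc3ccccc3)c1)[C@@H](c1cc(OCc3ccccc3)c(OCc3ccccc3)c(OCc3ccccc3)c1)O2)c1cc(OCc2ccccc2)c(OCc2ccccc2)c(OCc2ccccc2)c1 | intermediate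
20 | epigallocatechin 3,5-digallate, (2R,3R)-7-hydroxy-2-(3,4,5-trihydroxyphenyl)chromane-3,5-diyl bis(3,4,5-trihydroxybenzoate) | O=C(Oc1cc(O)cc2c1C[C@@H](OC(=O)c1cc(O)c(O)c(O)c1)[C@@H](c1cc(O)c(O)c(O)c1)O2)c1cc(O)c(O)c(O)c1 | target

Total step count: 9. Longest linear sequence: 7 steps (steps 3 to 9, from aldehyde 4).

Steps most likely to fail

Step 6 (aryne annulation). The aryllithium may add to the aryne faster than the alkoxide does. The aryl anion may be protonated, or may abstract the benzylic C2 hydrogen, before it closes. Lithiation may also occur partly between F and OBn, which would exchange the groups on O5 and O7. The fallback uses known chemistry, makes the two bonds one after the other, sets out from 3 and 11, and returns at 16. Aryllithium 12 is kept at −78 °C and quenched with methyl 4-methylbenzenesulfinate to give 5-(benzyloxy)-1-fluoro-3-(methoxymethoxy)-2-[(4-methylphenyl)sulfinyl]benzene F1, which can be freed from any regioisomer. The sulfinyl group activates the neighbouring fluoride, so alkoxide 13 replaces it by SNAr (THF–DMF, 0 °C) and forms O1–C8a in the aryl ether sulfoxide F2 (a mixture at sulfur, of no consequence). PhLi (THF, −78 °C) then effects sulfoxide–lithium exchange to the aryllithium F3, metalated at C4a only. On warming, F3 closes onto the chloride by Parham cyclialkylation and gives 16.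

Step 5 (selective chlorination). The electron-rich benzylic hydroxyl may be activated alongside the primary one, with ionisation, elimination or loss of configuration at C2. The fallback sets out from 10 and returns at 11, and replaces phosphonium activation by a sulfonate that is displaced separately. TsCl in pyridine at 0 °C sulfonylates the unhindered primary hydroxyl to give the primary 4-methylbenzenesulfonate F4 without creating a leaving group at the benzylic carbon. LiCl in DMF at 50 °C then displaces the sulfonate under neutral conditions to give 11.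

Step 9 (global debenzylation). The hydrogenolysis may stall at partly benzylated stages as polarity rises. The benzylic C2–O1 bond may be opened reductively. The C5 aryl ester may also be lost during a prolonged reaction. The fallback sets out from 19 and returns at 20, and replaces reduction by Lewis-acid dealkylation with a cation scavenger. BCl3 with pentamethylbenzene in CH2Cl2 at −78 °C cleaves aryl benzyl ethers without hydrogen or metal, and esters tolerate it. This fallback makes no new compound (F0).

Further compounds
F1 | step 6 | 5-(benzyloxy)-1-fluoro-3-(methoxymethoxy)-2-[(4-methylphenyl)sulfinyl]benzene | COCOc1cc(OCc2ccccc2)cc(F)c1S(=O)c1ccc(C)cc1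
F2 | step 6 | aryl ether sulfoxide, 5-(benzyloxy)-1-[(1R,2S)-3-chloro-2-(methoxymethoxy)-1-[3,4,5-tris(benzyloxy)phenyl]propoxy]-3-(methoxymethoxy)-2-[(4-methylphenyl)sulfinyl]benzene | ClC[C@@H](OCOC)[C@@H](c1cc(OCc2ccccc2)c(OCc2ccccc2)c(OCc2ccccc2)c1)Oc1cc(OCc2ccccc2)cc(OCOC)c1S(=O)c1ccc(C)cc1
F3 | step 6 | aryllithium, lithium counterpart of 15 | ClC[C@@H](OCOC)[C@@H](c1cc(OCc2ccccc2)c(OCc2ccccc2)c(OCc2ccccc2)c1)Oc1cc(OCc2ccccc2)cc(OCOC)c1[Li]
F4 | step 5 | primary 4-methylbenzenesulfonate, (2R,3R)-3-hydroxy-2-(methoxymethoxy)-3-[3,4,5-tris(benzyloxy)phenyl]propyl 4-methylbenzenesulfonate | Cc1ccc(cc1)S(=O)(=O)OC[C@@H](OCOC)[C@@H](c1cc(OCc2ccccc2)c(OCc2ccccc2)c(OCc2ccccc2)c1)O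
F0 | step 9 | none | none
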